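**Plan**

- Numbering: ring A = C1–C5 and C10 (methylene on C4, methyl on C5); ring B = C5–C10 (methyl on C8, methyl and arylmethyl on C9, H on C10); α is the face of H10, β the face of the C5 methyl. Feature used: H10 and the C5 methyl are trans across the ring fusion and C4 carries a functional carbon next to the quaternary C5, so ring A is the [4+2] adduct of an (E)-α-methyl enal (C5=C10, formyl = C6) and a 1-siloxybutadiene (C1–C4, oxygen on C4).
- Cuts, in retrosynthetic order: C4=CH2 (Wittig), C8–CH3 (methylenation, hydrogenation), C9–CH2Ar (enolate alkylation), C6=C7 (aldol condensation), then C4–C5 and C1–C10 (Diels–Alder).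
- Forward: ring A by the cycloaddition; ring B by aldol condensation of a C8 methyl ketone (carried as a dioxolane, C7 is its methyl) onto the C6 aldehyde; then the aryl unit at C9, the C8 methyl, and last the C4 methylene.
- Stereochemistry: C5 from the chiral Lewis acid; C10 from the (E) alkene geometry; C9 by alkylation anti to the C5 methyl; C8 by hydrogenation on the α face. C4 and the early C9 centre are temporary.

Key step: step 5

Assumption: the (S)-oxazaborolidinium catalyst is taken, from the formyl C–H···O binding model, to expose the Cα-Re face of the enal, which is the face that gives 5S. C9 is carried as a mixture of epimers until it is enolised, and C4 is drawn as the endo (formyl cis to siloxy) adduct, although either C4 epimer would serve.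

**Route**

Step 1
Reactants: 1 ethyl 2-methyl-3-oxobutanoate (racemic)
Product: 2 ethyl 2-(2-methyl-1,3-dioxolan-2-yl)propanoate (racemic)
Conditions: ethylene glycol, TsOH (cat.), toluene, Dean–Stark, reflux
Reagents that add atoms: ethylene glycol, OCCO
Why: Acid-catalysed ketalisation with azeotropic removal of water masks only the ketone (future C8), since the ester cannot form a ketal.

Step 2
Reactants: 2 ethyl 2-(2-methyl-1,3-dioxolan-2-yl)propanoate
Product: 3 2-(2-methyl-1,3-dioxolan-2-yl)propanal (racemic)
Conditions: DIBAL-H (1.05 equiv), CH2Cl2, −78 °C; MeOH, aq. Rochelle salt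
Reagents that add atoms: none
Why: Partial ester reduction with DIBAL-H at low temperature should stop at the aldehyde because the aluminium hemiacetal, chelated by a dioxolane oxygen, collapses only on work-up.

Step 3
Reactants: 3 2-(2-methyl-1,3-dioxolan-2-yl)propanal; 4 2-(triphenyl-λ5-phosphanylidene)propanal
Product: 5 (E)-2-methyl-4-(2-methyl-1,3-dioxolan-2-yl)pent-2-enal (racemic at the future C9)
Conditions: toluene, 90 °C
Reagents that add atoms: none
Why: Wittig olefination with the stabilised formyl ylide is E-selective and the ylide does not react on with the less electrophilic α-methyl enal it produces.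

Step 4
Reactants: 6 (E)-but-2-enal (crotonaldehyde)
Product: 7 (E)-1-(tert-butyldimethylsilyloxy)buta-1,3-diene
Conditions: TBSOTf, Et3N, Et2O, 0 °C → rt
Reagents that add atoms: tert-butyldimethylsilyl triflate, CC(C)(C)[Si](C)(C)OS(=O)(=O)C(F)(F)F
Why: O-Silylation of the enal followed by γ-deprotonation (vinylogous silyl enol ether formation) should give mainly the (E)-dienol ether, and any Z isomer is inert in the cycloaddition.

Step 5
Reactants: 5 (E)-2-methyl-4-(2-methyl-1,3-dioxolan-2-yl)pent-2-enal; 7 (E)-1-(tert-butyldimethylsilyloxy)buta-1,3-diene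
Product: 8 (1S,2R,6S)-2-(tert-butyldimethylsilyloxy)-1-methyl-6-[1-(2-methyl-1,3-dioxolan-2-yl)ethyl]cyclohex-3-ene-1-carbaldehyde (both epimers at the side-chain CH = C9)
Conditions: (S)-o-tolyl-diphenylprolinol oxazaborolidine (20 mol %), Tf2NH (17 mol %), 7 (2.5 equiv), CH2Cl2, −78 → −40 °C
Reagents that add atoms: none
Why: The triflimide-protonated oxazaborolidine binds the formyl oxygen of 5 with the formyl C–H held by the ring oxygen, lowers the enal LUMO and lets the s-cis diene add across C5=C10 in a concerted, asynchronous, normal-demand [4+2] cycloaddition; the closest known type is the oxazaborolidinium-catalysed Diels–Alder reaction of α-substituted enals with oxygenated butadienes that creates a formyl-bearing quaternary carbon. Ring A closes as a six-membered carbocycle by suprafacial union of the four diene carbons (C1–C4) with the two alkene carbons, forming C1–C10 (the leading bond) and C4–C5. C5 is set by the catalyst, whose aryl group screens one enal face so that the diene should add to the Cα-Re face; C10 follows from C5 because the (E) geometry is transferred suprafacially (formyl and C9 chain trans, hence C5 methyl trans to H10); C4 follows from the endo position of the formyl group relative to the (E)-siloxy terminus and is not needed later. The step needs ortho regiochemistry, secured by the siloxy donor that makes the unsubstituted diene terminus the nucleophilic end bonding to the β-carbon C10; it needs enantioface control, which comes from the catalyst; and it needs C=C over C=O chemoselectivity, secured by the weak nucleophilicity of a mono-oxygenated diene toward the bound carbonyl. The dioxolane and the bulky silyl ether are chosen to survive the Lewis acid.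

Step 6
Reactants: 8 Diels–Alder adduct
Product: 11 trans-fused dienone 4α-(tert-butyldimethylsilyloxy)-5β,9α-dimethyl-10α-H-decala-2,6-dien-8-one, via keto aldehyde 9 (not isolated), via ring-B aldol 10 (not isolated)
Conditions: PPTS, acetone/H2O (4:1), 60 °C; concentrate; then KOH, MeOH, 0 → 45 °C
Reagents that add atoms: water, O
Why: Acetal hydrolysis followed by intramolecular aldol condensation (Robinson-type closure) should close ring B because only the methyl (C7) enolate can reach the non-enolisable C6 aldehyde through a six-membered transition state, E1cB dehydration gives the C6=C7 enone, and the base equilibrates C9 to the equatorial methyl epimer.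

Step 7
Reactants: 12 methyl vanillate (methyl 4-hydroxy-3-methoxybenzoate)
Product: 13 methyl 3-formyl-4-hydroxy-5-methoxybenzoate
Conditions: hexamethylenetetramine, TFA, 85 °C; then 2 M aq. HCl
Reagents that add atoms: hexamethylenetetramine, C1N2CN3CN1CN(C2)C3; water, O
Why: Duff formylation places the formyl group at the only free position ortho to the phenol.

Step 8
Reactants: 13 methyl 3-formyl-4-hydroxy-5-methoxybenzoate
Product: 14 methyl 3-formyl-5-methoxy-4-(methoxymethoxy)benzoate
Conditions: MOMCl, i-Pr2NEt, CH2Cl2, 0 °C → rt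
Reagents that add atoms: chloromethyl methyl ether, COCCl
Why: O-Alkylation of the acidic phenol gives the MOM ether, which is stable to hydride, phosphine/CBr4, enolates, hydrogenation and organozinc–titanium reagents.

Step 9
Reactants: 14 methyl 3-formyl-5-methoxy-4-(methoxymethoxy)benzoate
Product: 15 methyl 3-(hydroxymethyl)-5-methoxy-4-(methoxymethoxy)benzoate
Conditions: NaBH4, MeOH, 0 °C
Reagents that add atoms: none
Why: Borohydride reduction is chemoselective for the aldehyde over the benzoate ester at 0 °C.

Step 10
Reactants: 15 methyl 3-(hydroxymethyl)-5-methoxy-4-(methoxymethoxy)benzoate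
Product: 16 methyl 3-(bromomethyl)-5-methoxy-4-(methoxymethoxy)benzoate
Conditions: CBr4, PPh3, CH2Cl2, 0 °C
Reagents that add atoms: carbon tetrabromide, BrC(Br)(Br)Br
Why: Appel bromination converts the benzylic alcohol to the bromide under neutral conditions that leave the MOM acetal intact.

Step 11
Reactants: 11 trans-fused dienone; 16 methyl 3-(bromomethyl)-5-methoxy-4-(methoxymethoxy)benzoate
Product: 18 C9-benzylated dienone 4α-(tert-butyldimethylsilyloxy)-9α-[(3-methoxy-5-methoxycarbonyl-2-methoxymethoxyphenyl)methyl]-5β,9β-dimethyl-10α-H-decala-2,6-dien-8-one, via lithium dienolate 17 (not isolated)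
Conditions: LDA (1.15 equiv), THF, −78 °C; then 16 (1.3 equiv), DMPU, −78 → −30 °C
Reagents that add atoms: none
Why: Kinetic α′-deprotonation of the enone can occur only at C9 (C5 is quaternary, C7 is sp2), and SN2 alkylation of the cross-conjugated dienolate by the benzylic bromide should take place on the α face, opposite the C5 methyl that lies 1,3-syn over the β face of C9, giving 9α-arylmethyl and 9β-methyl.

Step 12
Reactants: 18 C9-benzylated dienone
Product: 19 saturated ketone 4α-(tert-butyldimethylsilyloxy)-9α-arylmethyl-5β,9β-dimethyl-10α-H-decalin-8-one (aryl = 3-methoxy-5-methoxycarbonyl-2-methoxymethoxyphenyl)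
Conditions: H2 (1 atm), 10% Pd/C, EtOAc, rt
Reagents that add atoms: none
Why: Heterogeneous catalytic hydrogenation reduces the two disubstituted alkenes (C2=C3 and the C6=C7 enone) without creating a stereocentre and leaves the ketone, benzoate, MOM and silyl ether untouched.

Step 13
Reactants: 19 saturated C8 ketone
Product: 20 8-methylene compound 4α-(tert-butyldimethylsilyloxy)-9α-arylmethyl-5β,9β-dimethyl-8-methylene-10α-H-decalin
Conditions: Zn, CH2Br2, TiCl4 (pre-formed Lombardo reagent), THF/CH2Cl2, 0 °C → rt
Reagents that add atoms: dibromomethane, BrCBr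
Why: Takai–Lombardo methylenation uses a non-basic gem-dimetallic reagent that adds to hindered ketones and does not attack the benzoate ester, which a hot phosphorus ylide or methyllithium would.

Step 14
Reactants: 20 8-methylene compound
Product: 21 4α-(tert-butyldimethylsilyloxy)-9α-arylmethyl-5β,8β,9β-trimethyl-10α-H-decalin
Conditions: H2 (1 atm), 10% Pd/C, EtOAc, rt
Reagents that add atoms: none
Why: Catalytic hydrogenation of the 1,1-disubstituted alkene should deliver hydrogen to the α face of C8, away from the axial β-methyls on C9 and C5, giving the equatorial 8β-methyl (8S).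

Step 15
Reactants: 21 silyl ether
Product: 22 4α-hydroxy-9α-arylmethyl-5β,8β,9β-trimethyl-10α-H-decalin (aryl still MOM-protected)
Conditions: TBAF, THF, 45 °C
Reagents that add atoms: none
Why: Fluoride-induced desilylation frees the hindered secondary alcohol while the MOM ether and methyl ester stay in place.

Step 16
Reactants: 22 C4 alcohol
Product: 23 4-ketone 9α-arylmethyl-5β,8β,9β-trimethyl-10α-H-decalin-4-one (aryl MOM-protected)
Conditions: Dess–Martin periodinane, CH2Cl2, rt
Reagents that add atoms: none
Why: Dess–Martin oxidation gives the ketone under near-neutral conditions, and no stereocentre is at risk because C5 is quaternary.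

Step 17
Reactants: 23 MOM-protected 4-ketone
Product: 24 phenol ketone methyl 4-hydroxy-3-methoxy-5-{[(5β,8β,9β)-trimethyl-4-oxo-10α-H-decalin-9α-yl]methyl}benzoate
Conditions: 2 M aq. HCl/MeOH (1:4), 45 °C
Reagents that add atoms: none
Why: Acid-catalysed acetal hydrolysis removes the MOM group before the exocyclic alkene exists, so that no acid ever meets the acid-sensitive alkene–phenol pair of the target.

Step 18
Reactants: 24 phenol ketone
Product: 27 polyfibrospongol A, (5S,8S,9R,10S), via ketone potassium phenoxide 25 (not isolated), via olefin potassium phenoxide 26 (not isolated)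
Conditions: KOt-Bu (1.0 equiv), THF, 0 °C; then Ph3P=CH2 (from Ph3PCH3Br/KOt-Bu, 5 equiv), toluene/THF, 80 °C; aq. NH4Cl
Reagents that add atoms: methyltriphenylphosphonium bromide, C[P+](c1ccccc1)(c1ccccc1)c1ccccc1.[Br-]
Why: Wittig methylenation with excess ylide should convert the hindered C4 ketone next to the quaternary C5 into the exocyclic alkene, while the phenoxide formed first makes the para ester too electron-rich to be acylated by the ylide; no stereocentre is created or touched.

**Compound list**

1 | ethyl 2-methyl-3-oxobutanoate | CCOC(=O)C(C)C(C)=O | starting material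
2 | ethyl 2-(2-methyl-1,3-dioxolan-2-yl)propanoate | CCOC(=O)C(C)C1(C)OCCO1 | intermediate
3 | 2-(2-methyl-1,3-dioxolan-2-yl)propanal | O=CC(C)C1(C)OCCO1 | intermediate
4 | 2-(triphenyl-λ5-phosphanylidene)propanal | CC(C=O)=P(c1ccccc1)(c1ccccc1)c1ccccc1 | starting material
5 | (E)-2-methyl-4-(2-methyl-1,3-dioxolan-2-yl)pent-2-enal | O=C/C(C)=C/C(C)C1(C)OCCO1 | intermediate
6 | (E)-but-2-enal | C/C=C/C=O | starting material
7 | (E)-1-(tert-butyldimethylsilyloxy)buta-1,3-diene | C=C/C=C/O[Si](C)(C)C(C)(C)C | intermediate
8 | (1S,2R,6S)-2-(tert-butyldimethylsilyloxy)-1-methyl-6-[1-(2-methyl-1,3-dioxolan-2-yl)ethyl]cyclohex-3-ene-1-carbaldehyde, C9 epimers | O=C[C@]1(C)[C@H](O[Si](C)(C)C(C)(C)C)C=CC[C@H]1C(C)C2(C)OCCO2 | intermediate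
9 | keto aldehyde: (1S,2R,6S)-2-(tert-butyldimethylsilyloxy)-1-methyl-6-(3-oxobutan-2-yl)cyclohex-3-ene-1-carbaldehyde, C9 epimers | O=C[C@]1(C)[C@H](O[Si](C)(C)C(C)(C)C)C=CC[C@H]1C(C)C(C)=O | intermediate
10 | ring-B aldol: 4α-(tert-butyldimethylsilyloxy)-6-hydroxy-5β,9-dimethyl-10α-H-decal-2-en-8-one, C6 and C9 epimers | CC(C)(C)[Si](C)(C)O[C@@H]1C=CC[C@H]2C(C)C(=O)CC(O)[C@]12C | intermediate
11 | 4α-(tert-butyldimethylsilyloxy)-5β,9α-dimethyl-10α-H-decala-2,6-dien-8-one | CC(C)(C)[Si](C)(C)O[C@@H]1C=CC[C@H]2[C@H](C)C(=O)C=C[C@]12C | intermediate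
12 | methyl vanillate | COC(=O)c1ccc(O)c(OC)c1 | starting material
13 | methyl 3-formyl-4-hydroxy-5-methoxybenzoate | COC(=O)c1cc(C=O)c(O)c(OC)c1 | intermediate
14 | methyl 3-formyl-5-methoxy-4-(methoxymethoxy)benzoate | COC(=O)c1cc(C=O)c(OCOC)c(OC)c1 | intermediate
15 | methyl 3-(hydroxymethyl)-5-methoxy-4-(methoxymethoxy)benzoate | COC(=O)c1cc(CO)c(OCOC)c(OC)c1 | intermediate
16 | methyl 3-(bromomethyl)-5-methoxy-4-(methoxymethoxy)benzoate | COC(=O)c1cc(CBr)c(OCOC)c(OC)c1 | intermediate
17 | lithium 2,6,8(9)-trien-8-olate of 11 (cross-conjugated dienolate) | CC(C)(C)[Si](C)(C)O[C@@H]1C=CC[C@H]2C(C)=C([O-])C=C[C@]12C.[Li+] | intermediate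
18 | 4α-(tert-butyldimethylsilyloxy)-9α-[(3-methoxy-5-methoxycarbonyl-2-methoxymethoxyphenyl)methyl]-5β,9β-dimethyl-10α-H-decala-2,6-dien-8-one | CC(C)(C)[Si](C)(C)O[C@@H]1C=CC[C@H]2[C@](C)(Cc3cc(C(=O)OC)cc(OC)c3OCOC)C(=O)C=C[C@]12C | intermediate
19 | saturated 8-ketone of 18 (trans-decalin-8-one) | CC(C)(C)[Si](C)(C)O[C@@H]1CCC[C@H]2[C@](C)(Cc3cc(C(=O)OC)cc(OC)c3OCOC)C(=O)CC[C@]12C | intermediate
20 | 8-methylene compound | CC(C)(C)[Si](C)(C)O[C@@H]1CCC[C@H]2[C@](C)(Cc3cc(C(=O)OC)cc(OC)c3OCOC)C(=C)CC[C@]12C | intermediate
21 | 8β-methyl compound (4α-OTBS, aryl MOM ether) | CC(C)(C)[Si](C)(C)O[C@@H]1CCC[C@H]2[C@](C)(Cc3cc(C(=O)OC)cc(OC)c3OCOC)[C@@H](C)CC[C@]12C | intermediate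
22 | 4α-alcohol (aryl MOM ether) | O[C@@H]1CCC[C@H]2[C@](C)(Cc3cc(C(=O)OC)cc(OC)c3OCOC)[C@@H](C)CC[C@]12C | intermediate
23 | 4-ketone (aryl MOM ether) | O=C1CCC[C@H]2[C@](C)(Cc3cc(C(=O)OC)cc(OC)c3OCOC)[C@@H](C)CC[C@]12C | intermediate
24 | 4-ketone with free phenol | O=C1CCC[C@H]2[C@](C)(Cc3cc(C(=O)OC)cc(OC)c3O)[C@@H](C)CC[C@]12C | intermediate
25 | potassium phenoxide of 24 | O=C1CCC[C@H]2[C@](C)(Cc3cc(C(=O)OC)cc(OC)c3[O-])[C@@H](C)CC[C@]12C.[K+] | intermediate
26 | potassium phenoxide of the target | C=C1CCC[C@H]2[C@](C)(Cc3cc(C(=O)OC)cc(OC)c3[O-])[C@@H](C)CC[C@]12C.[K+] | intermediate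
27 | polyfibrospongol A | C=C1CCC[C@H]2[C@](C)(Cc3cc(C(=O)OC)cc(OC)c3O)[C@@H](C)CC[C@]12C | target

**Step count and risks**

Total: 18 steps. Longest linear sequence: 13 steps (steps 1–3, 5, 6, 11–18).

Step 5. The β-branched, trisubstituted enal may add the diene too slowly, so that enantioface and endo control erode and the diene is lost to protodesilylation or to addition at the bound carbonyl. The fallback removes the branching from the dienophile and adds the C9 methyl afterwards. It sets out from 4 and 7 and uses purchased ethyl 2-(2-methyl-1,3-dioxolan-2-yl)acetate F1. DIBAL-H reduction would give 2-(2-methyl-1,3-dioxolan-2-yl)acetaldehyde F2, and Wittig reaction with 4 would give (E)-2-methyl-4-(2-methyl-1,3-dioxolan-2-yl)but-2-enal F3, which is less hindered at the β-carbon. The same catalysed cycloaddition with 7 should give the 9-desmethyl adduct F4. PPTS hydrolysis and then KOH/MeOH would lead through the 9-desmethyl keto aldehyde F5 and the 9-desmethyl ring-B aldol F6 to the 9-desmethyl dienone F7. LDA would convert F7 into the lithium dienolate F8, and iodomethane would methylate it at C9. The route is rejoined at 11.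

Step 11. Formation of the C9 quaternary centre on the rather flat cross-conjugated dienolate may be slow or may show poor facial discrimination. The fallback generates the chair-like, tetrasubstituted enolate of the saturated trans-decalone instead, the enolate type for which alkylation anti to the angular methyl is established. It sets out from 11. Hydrogenation (H2, Pd/C) would give the saturated 4α-silyloxy-5β,9α-dimethyl-decalin-8-one F9. Thermodynamic silylation (TMSCl, NaI, Et3N, MeCN) would give the Δ8(9) trimethylsilyl enol ether F10. One equivalent of MeLi would release the regiodefined lithium enolate F11, which would be alkylated with 16 in THF/DMPU. The route is rejoined at 19, so step 12 is not needed.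

Step 14. Delivery of hydrogen from the catalyst surface may not discriminate well enough between the two faces of the C8 methylene, which would give the 8-epimer alongside 21. The fallback moves the control from surface approach to the preference of a C8 tertiary radical for axial hydrogen-atom capture. It sets out from 20 and uses hydrogen-atom-transfer hydrogenation (Mn(dpm)3, PhSiH3, t-BuOOH, i-PrOH, rt), which should favour the thermodynamically preferred equatorial 8β-methyl. It returns at 21 and makes no new compound.

**Further compounds**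

F1 | step 5 | ethyl 2-(2-methyl-1,3-dioxolan-2-yl)acetate | CCOC(=O)CC1(C)OCCO1
F2 | step 5 | 2-(2-methyl-1,3-dioxolan-2-yl)acetaldehyde | O=CCC1(C)OCCO1
F3 | step 5 | (E)-2-methyl-4-(2-methyl-1,3-dioxolan-2-yl)but-2-enal | O=C/C(C)=C/CC1(C)OCCO1
F4 | step 5 | (1S,2R,6S)-2-(tert-butyldimethylsilyloxy)-1-methyl-6-[(2-methyl-1,3-dioxolan-2-yl)methyl]cyclohex-3-ene-1-carbaldehyde | O=C[C@]1(C)[C@H](O[Si](C)(C)C(C)(C)C)C=CC[C@H]1CC2(C)OCCO2
F5 | step 5 | (1S,2R,6S)-2-(tert-butyldimethylsilyloxy)-1-methyl-6-(2-oxopropyl)cyclohex-3-ene-1-carbaldehyde | O=C[C@]1(C)[C@H](O[Si](C)(C)C(C)(C)C)C=CC[C@H]1CC(C)=O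
F6 | step 5 | 4α-(tert-butyldimethylsilyloxy)-6-hydroxy-5β-methyl-10α-H-decal-2-en-8-one | CC(C)(C)[Si](C)(C)O[C@@H]1C=CC[C@H]2CC(=O)CC(O)[C@]12C
F7 | step 5 | 4α-(tert-butyldimethylsilyloxy)-5β-methyl-10α-H-decala-2,6-dien-8-one | CC(C)(C)[Si](C)(C)O[C@@H]1C=CC[C@H]2CC(=O)C=C[C@]12C
F8 | step 5 | lithium dienolate of F7 | CC(C)(C)[Si](C)(C)O[C@@H]1C=CC[C@H]2C=C([O-])C=C[C@]12C.[Li+]
F9 | step 11 | 4α-(tert-butyldimethylsilyloxy)-5β,9α-dimethyl-10α-H-decalin-8-one | CC(C)(C)[Si](C)(C)O[C@@H]1CCC[C@H]2[C@H](C)C(=O)CC[C@]12C
F10 | step 11 | 4α-(tert-butyldimethylsilyloxy)-5β,9-dimethyl-8-(trimethylsilyloxy)-10α-H-decal-8(9)-ene | CC(C)(C)[Si](C)(C)O[C@@H]1CCC[C@H]2C(C)=C(O[Si](C)(C)C)CC[C@]12C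
F11 | step 11 | lithium 8(9)-en-8-olate of F9 | CC(C)(C)[Si](C)(C)O[C@@H]1CCC[C@H]2C(C)=C([O-])CC[C@]12C.[Li+]
F0 | step 14 | none | none
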